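**Retrosynthetic overview**

- Numbering: ring C1(Me)=C2, C3(OH), C4(i-Pr), C5(O-aroyl), C6, C7(Me)=C8, C9, C10; C11 is the isopropyl methine and C12 one of its methyl carbons.
- Feature: in the ten-membered ring the carbinol C3 is allylic to C1=C2 and adjacent to C4, whose isopropyl group is a hydrogenated isopropenyl group; C2=C1 / C3(OH) / C4–C11(=C12) is the retron of a [2,3]-Wittig shift.
- Disconnection of C3–C4: the ten-membered carbocycle comes by ring contraction from the 13-membered (Z,Z,Z) cyclic bis-allylic ether 26, in which oxygen links C3 and C12.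
- 26 comes from the acyclic hydroxy chloride 24 by Williamson closure of O–C12; the chain is built from nerol (C1–C3, C8–C10), an iodo-ylide (C7), (S)-glycidol (C4–C6, sets C5) and a Still–Gennari phosphonate (C11, C12).
- Ring order: 13-membered oxacycle (step 13), then ten-membered carbocycle (step 14); hydrogenation, silyl exchange and 4-hydroxybenzoylation of O5 finish the route.

Key step: step 14

Remark: the lithiated allylic ether 27 is assumed to be configurationally labile at C3, so that C3 is set in the sigmatropic shift and not in the deprotonation.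

**Route**

Step 1
Reactants: 1 nerol
Product: 3 neryl 4-methoxybenzyl ether, via sodium nerolate 2 (not isolated)
Conditions: NaH, 4-methoxybenzyl chloride, Bu4NI (cat.), THF/DMF, 0 °C → rt
Reagents that add atoms: 4-methoxybenzyl chloride, COc1ccc(CCl)cc1; sodium hydride, [Na+].[H-] (sodium only in intermediate 2)
Why: Williamson etherification of the primary allylic alkoxide with a benzylic chloride; the resulting ether should survive the basic, organometallic and hydride steps up to step 11 and can later be removed oxidatively beside a silyl ether.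

Step 2
Reactants: 3 neryl 4-methoxybenzyl ether
Product: 4 terminal epoxide of 3 (racemic at the oxirane CH)
Conditions: mCPBA (1 equiv), NaHCO3, CH2Cl2, −20 → 0 °C
Reagents that add atoms: 3-chloroperoxybenzoic acid, OOC(=O)c1cccc(Cl)c1
Why: Prilezhaev epoxidation should select the remote isopropylidene alkene, which is more electron-rich than the C1=C2 alkene deactivated by the allylic ether oxygen; the new stereocentre is destroyed in step 3.

Step 3
Reactants: 4 terminal epoxide
Product: 6 (4Z)-6-(4-methoxybenzyloxy)-4-methylhex-4-enal, via vicinal diol 5 (not isolated)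
Conditions: H5IO6, THF/H2O, 0 °C
Reagents that add atoms: none
Why: acid-mediated hydrolysis of the epoxide to the diol and periodate glycol cleavage (Malaprade reaction) in one flask should give the aldehyde C8 and acetone without touching the Z-alkene or the benzylic ether.

Step 4
Reactants: 6 aldehyde; 7 ethyltriphenylphosphonium iodide
Product: 11 (2Z,6Z)-7-iodo-3-methylocta-2,6-dienyl 4-methoxybenzyl ether, via ethylidenetriphenylphosphorane 8 (not isolated), via (1-iodoethyl)triphenylphosphonium iodide 9 (not isolated), via (1-iodoethylidene)triphenylphosphorane 10 (not isolated)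
Conditions: 7, n-BuLi, THF, 0 °C → rt; I2, −78 °C; NaN(SiMe3)2, −20 °C; then 6, −78 → −20 °C
Reagents that add atoms: iodine, II
Why: Wittig olefination with the α-iodo ylide (Stork–Zhao type) under kinetic control should give the Z-iodoalkene with iodine cis to the chain, which fixes the C7=C8 geometry once C6 takes the place of iodine.

Step 5
Reactants: 12 (S)-glycidol
Product: 13 (R)-glycidyl triethylsilyl ether
Conditions: Et3SiCl, Et3N, DMAP (cat.), CH2Cl2, 0 °C
Reagents that add atoms: chlorotriethylsilane, CC[Si](Cl)(CC)CC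
Why: silylation of the primary alcohol touches no bond at the stereocentre (the descriptor changes from S to R only through the priority rules), and this carbon becomes C5.

Step 6
Reactants: 11 Z-alkenyl iodide; 13 (R)-glycidyl triethylsilyl ether
Product: 15 (2R,4Z,8Z)-10-(4-methoxybenzyloxy)-4,8-dimethyl-1-(triethylsilyloxy)deca-4,8-dien-2-ol, via alkenyllithium 14 (not isolated)
Conditions: 11, t-BuLi (2 equiv), Et2O, −78 °C; then 13, BF3·OEt2, THF, −78 °C; H2O
Reagents that add atoms: tert-butyllithium, [Li]C(C)(C)C (lithium only in intermediate 14)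
Why: iodine–lithium exchange proceeds with retention of alkene geometry and the BF3-promoted SN2 opening of the terminal epoxide at its CH2 carbon forms C6–C7; C5 is carried over unchanged from glycidol.

Step 7
Reactants: 15 secondary alcohol
Product: 16 bis(triethylsilyl) ether
Conditions: Et3SiCl, imidazole, DMAP (cat.), CH2Cl2, 0 °C → rt
Reagents that add atoms: chlorotriethylsilane, CC[Si](Cl)(CC)CC
Why: routine silylation of the secondary C5 hydroxyl installs the ether that is carried through the key step.

Step 8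
Reactants: 16 bis(triethylsilyl) ether
Product: 17 (2R)-2-(triethylsilyloxy) aldehyde
Conditions: (COCl)2, DMSO, CH2Cl2, −78 → −30 °C; then Et3N, −78 → 0 °C
Reagents that add atoms: none
Why: under Swern conditions a primary triethylsilyl ether is cleaved and oxidised in place while the secondary one stays, and the cold amine work-up should avoid epimerisation of the α-silyloxy aldehyde.

Step 9
Reactants: 17 α-silyloxy aldehyde; 18 ethyl 2-[bis(2,2,2-trifluoroethoxy)phosphoryl]propanoate
Product: 20 ethyl (2Z,4R,6Z,10Z)-trienoate, via potassium phosphonate carbanion 19 (not isolated)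
Conditions: 18, KN(SiMe3)2, 18-crown-6, THF, −78 °C; then 17
Reagents that add atoms: potassium bis(trimethylsilyl)amide, C[Si](C)(C)[N-][Si](C)(C)C.[K+] (potassium only in intermediate 19)
Why: Still–Gennari olefination with the electron-poor phosphonate under dissociating conditions should give the kinetic Z-enoate, placing the ester carbon C12 cis to C5 across C11=C4.

Step 10
Reactants: 20 Z-enoate
Product: 21 (2Z)-allylic alcohol
Conditions: i-Bu2AlH (2.5 equiv), CH2Cl2, −78 °C; aq. potassium sodium tartrate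
Reagents that add atoms: none
Why: 1,2-reduction of the enoate by i-Bu2AlH gives the allylic alcohol without change of alkene geometry and leaves the silyl and benzylic ethers alone.

Step 11
Reactants: 21 allylic alcohol
Product: 23 allylic chloride, via allylic mesylate 22 (not isolated)
Conditions: MsCl, Et3N, CH2Cl2, −20 °C; then LiCl, THF, 0 °C → rt
Reagents that add atoms: lithium chloride, [Li+].[Cl-]; methanesulfonyl chloride, CS(=O)(=O)Cl (atoms only in intermediate 22)
Why: mesylation and SN2 displacement by chloride at the primary allylic carbon C12 run under non-acidic conditions, so the triethylsilyl ether and the alkene geometry should be kept.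

Step 12
Reactants: 23 allylic chloride
Product: 24 (2Z,6Z,9R,10Z)-12-chloro-3,7,11-trimethyl-9-(triethylsilyloxy)dodeca-2,6,10-trien-1-ol
Conditions: DDQ, CH2Cl2/aq. pH 7 phosphate buffer, 0 °C
Reagents that add atoms: none
Why: oxidative cleavage of the 4-methoxybenzyl ether by DDQ (hydride abstraction, then hydrolysis of the oxocarbenium ion) frees O3; the buffer protects the silyl ether and the allylic chloride is inert to the oxidant.

Step 13
Reactants: 24 hydroxy chloride
Product: 26 (3Z,5R,7Z,11Z)-3,7,11-trimethyl-5-(triethylsilyloxy)-1-oxacyclotrideca-3,7,11-triene, via sodium alkoxide 25 (not isolated)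
Conditions: NaH, Bu4NI (cat.), THF, reflux, slow addition of 24 (high dilution)
Reagents that add atoms: sodium hydride, [Na+].[H-] (sodium only in intermediate 25)
Why: intramolecular Williamson etherification of the primary alkoxide on the primary allylic chloride (iodide catalysis) closes the 13-membered ether, the three cis alkenes folding the chain so that the ends meet, and high dilution suppresses oligomers.

Step 14
Reactants: 26 13-membered cyclic bis-allylic ether
Product: 29 (1Z,3R,4R,5R,7Z)-1,7-dimethyl-4-(prop-1-en-2-yl)-5-(triethylsilyloxy)cyclodeca-1,7-dien-3-ol, via C3-lithiated ether 27 (not isolated), via lithium alkoxide 28 (not isolated)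
Conditions: n-BuLi, THF, −78 → −40 °C; then aq. NH4Cl, −78 °C
Reagents that add atoms: n-butyllithium, CCCC[Li] (lithium only in intermediates 27 and 28)
Why: n-BuLi removes a proton from the ether CH2 carbon C3, which is allylic to C1=C2, and the α-oxy allyllithium 27 undergoes a concerted suprafacial [2,3]-Wittig shift through a five-membered envelope transition state in which C3 bonds to C4 while the O–C12 bond breaks and the C11=C4 alkene moves to C11=C12, leaving the lithium alkoxide 28. The closest known reaction type is the [2,3]-Wittig ring contraction of 13-membered bis-allylic ethers of the farnesyl type to ten-membered homoallylic alcohols that carry an isopropenyl group next to the carbinol. The ten-membered carbocycle is closed by contraction of the 13-membered oxacycle (the new C3–C4 bond spans the ring and O, C12 and C11 leave it), not by an end-to-end cyclisation. C3 is set by the exo (pseudo-equatorial) position of the C2 vinyl arm on the envelope together with the cis geometry of the C11=C4 alkene, which should give the syn-type product with the C3 hydroxyl and the C4 isopropenyl group cis on the ring. C4 is set by the C5 stereocentre: with the C5–H bond eclipsing C4=C11 to avoid allylic 1,3-strain with C12, the ring tether through C6 brings C3 to the alkene face opposite the triethylsilyloxy group, so that the isopropenyl group ends trans to O5. The step needs lithiation at C3 and not at C12 and a [2,3]- and not a [1,2]-shift; C12 is shielded by the C11 methyl group and the cis C5 silyloxy substituent and its anion could only rearrange by forming a quaternary centre at C1, and the low temperature disfavours the radical [1,2]-pathway.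

Step 15
Reactants: 29 isopropenyl carbinol
Product: 30 (1Z,3R,4R,5R,7Z)-1,7-dimethyl-4-(propan-2-yl)-5-(triethylsilyloxy)cyclodeca-1,7-dien-3-ol
Conditions: H2 (1 atm), RhCl(PPh3)3 (cat.), benzene, rt
Reagents that add atoms: none
Why: homogeneous hydrogenation with RhCl(PPh3)3 should reduce the unhindered 1,1-disubstituted isopropenyl alkene and leave the two trisubstituted ring alkenes; no stereocentre is formed.

Step 16
Reactants: 30 C3 alcohol
Product: 31 C3 tert-butyldimethylsilyl ether
Conditions: t-BuMe2SiOTf, 2,6-lutidine, CH2Cl2, −78 → 0 °C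
Reagents that add atoms: tert-butyldimethylsilyl trifluoromethanesulfonate, CC(C)(C)[Si](C)(C)OS(=O)(=O)C(F)(F)F
Why: the silyl triflate silylates the hindered secondary allylic alcohol under buffered conditions that leave the triethylsilyl ether in place.

Step 17
Reactants: 31 bis-silyl ether
Product: 32 C5 alcohol
Conditions: PPTS (cat.), MeOH/CH2Cl2, 0 °C
Reagents that add atoms: none
Why: mild acid-catalysed methanolysis removes the less hindered triethylsilyl group much faster than the tert-butyldimethylsilyl group, and the weak acid at 0 °C should spare the acid-sensitive cyclodecadiene.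

Step 18
Reactants: 33 4-hydroxybenzoic acid
Product: 35 4-(tert-butyldimethylsilyloxy)benzoic acid, via silyl ester 34 (not isolated)
Conditions: t-BuMe2SiCl (2.2 equiv), imidazole, DMF, rt; then AcOH, THF/H2O, rt
Reagents that add atoms: tert-butylchlorodimethylsilane, CC(C)(C)[Si](C)(C)Cl
Why: exhaustive silylation followed by selective hydrolysis of the labile silyl ester gives the phenol-protected acid.

Step 19
Reactants: 32 C5 alcohol; 35 4-(tert-butyldimethylsilyloxy)benzoic acid
Product: 37 C5 4-(tert-butyldimethylsilyloxy)benzoate, via mixed anhydride 36 (not isolated)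
Conditions: 35, 2,4,6-Cl3C6H2COCl, Et3N, THF, rt; then 32, DMAP, toluene, rt → 40 °C
Reagents that add atoms: 2,4,6-trichlorobenzoyl chloride, O=C(Cl)c1c(Cl)cc(Cl)cc1Cl (atoms only in intermediate 36)
Why: Yamaguchi esterification: the acylpyridinium ion formed from the mixed anhydride acylates the hindered secondary C5 hydroxyl without touching any stereocentre.

Step 20
Reactants: 37 bis-silylated ester
Product: 38 target
Conditions: HF·pyridine, pyridine, THF, 0 °C → rt
Reagents that add atoms: none
Why: buffered fluoride desilylation removes the aryl and the allylic silyl ether in one operation under non-basic conditions, so the ester should neither migrate to O3 nor be cleaved.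

**Compound list** (ten-membered rings are named with the locants of the overview)

1 | nerol, (2Z)-3,7-dimethylocta-2,6-dien-1-ol | CC(C)=CCC/C(C)=C\CO | starting material
2 | sodium (2Z)-3,7-dimethylocta-2,6-dien-1-olate | CC(C)=CCC/C(C)=C\C[O-].[Na+] | intermediate (not isolated)
3 | 1-({[(2Z)-3,7-dimethylocta-2,6-dien-1-yl]oxy}methyl)-4-methoxybenzene | CC(C)=CCC/C(C)=C\COCc1ccc(OC)cc1 | intermediate
4 | 3-{(3Z)-5-[(4-methoxybenzyl)oxy]-3-methylpent-3-en-1-yl}-2,2-dimethyloxirane (racemic) | CC1(C)OC1CC/C(C)=C\COCc1ccc(OC)cc1 | intermediate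
5 | (6Z)-8-[(4-methoxybenzyl)oxy]-2,6-dimethyloct-6-ene-2,3-diol (racemic) | CC(C)(O)C(O)CC/C(C)=C\COCc1ccc(OC)cc1 | intermediate (not isolated)
6 | (4Z)-6-[(4-methoxybenzyl)oxy]-4-methylhex-4-enal | O=CCC/C(C)=C\COCc1ccc(OC)cc1 | intermediate
7 | ethyltriphenylphosphonium iodide | CC[P+](c1ccccc1)(c1ccccc1)c1ccccc1.[I-] | starting material
8 | ethylidenetriphenylphosphorane | CC=P(c1ccccc1)(c1ccccc1)c1ccccc1 | intermediate (not isolated)
9 | (1-iodoethyl)triphenylphosphonium iodide | CC(I)[P+](c1ccccc1)(c1ccccc1)c1ccccc1.[I-] | intermediate (not isolated)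
10 | (1-iodoethylidene)triphenylphosphorane | CC(I)=P(c1ccccc1)(c1ccccc1)c1ccccc1 | intermediate (not isolated)
11 | 1-({[(2Z,6Z)-7-iodo-3-methylocta-2,6-dien-1-yl]oxy}methyl)-4-methoxybenzene | C/C(I)=C/CC/C(C)=C\COCc1ccc(OC)cc1 | intermediate
12 | (S)-glycidol, [(2S)-oxiran-2-yl]methanol | OC[C@H]1CO1 | starting material
13 | triethyl{[(2R)-oxiran-2-yl]methoxy}silane | CC[Si](CC)(CC)OC[C@H]1CO1 | intermediate
14 | alkenyllithium from 11 (lithium in place of iodine, cis to the chain, geometry of 11 retained) | [Li]/C(C)=C\CC/C(C)=C\COCc1ccc(OC)cc1 | intermediate (not isolated)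
15 | (2R,4Z,8Z)-10-[(4-methoxybenzyl)oxy]-4,8-dimethyl-1-(triethylsilyloxy)deca-4,8-dien-2-ol | CC[Si](CC)(CC)OC[C@H](O)C/C(C)=C\CC/C(C)=C\COCc1ccc(OC)cc1 | intermediate
16 | (2R,4Z,8Z)-10-[(4-methoxybenzyl)oxy]-4,8-dimethyl-1,2-bis(triethylsilyloxy)deca-4,8-diene | CC[Si](CC)(CC)OC[C@H](O[Si](CC)(CC)CC)C/C(C)=C\CC/C(C)=C\COCc1ccc(OC)cc1 | intermediate
17 | (2R,4Z,8Z)-10-[(4-methoxybenzyl)oxy]-4,8-dimethyl-2-(triethylsilyloxy)deca-4,8-dienal | O=C[C@H](O[Si](CC)(CC)CC)C/C(C)=C\CC/C(C)=C\COCc1ccc(OC)cc1 | intermediate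
18 | ethyl 2-[bis(2,2,2-trifluoroethoxy)phosphoryl]propanoate | CCOC(=O)C(C)P(=O)(OCC(F)(F)F)OCC(F)(F)F | starting material
19 | potassium salt of the α-carbanion of 18 | CCOC(=O)[C-](C)P(=O)(OCC(F)(F)F)OCC(F)(F)F.[K+] | intermediate (not isolated)
20 | ethyl (2Z,4R,6Z,10Z)-12-[(4-methoxybenzyl)oxy]-2,6,10-trimethyl-4-(triethylsilyloxy)dodeca-2,6,10-trienoate | CCOC(=O)/C(C)=C\[C@H](O[Si](CC)(CC)CC)C/C(C)=C\CC/C(C)=C\COCc1ccc(OC)cc1 | intermediate
21 | (2Z,4R,6Z,10Z)-12-[(4-methoxybenzyl)oxy]-2,6,10-trimethyl-4-(triethylsilyloxy)dodeca-2,6,10-trien-1-ol | OC/C(C)=C\[C@H](O[Si](CC)(CC)CC)C/C(C)=C\CC/C(C)=C\COCc1ccc(OC)cc1 | intermediate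
22 | methanesulfonate of 21 | CS(=O)(=O)OC/C(C)=C\[C@H](O[Si](CC)(CC)CC)C/C(C)=C\CC/C(C)=C\COCc1ccc(OC)cc1 | intermediate (not isolated)
23 | (2Z,4R,6Z,10Z)-1-chloro-12-[(4-methoxybenzyl)oxy]-2,6,10-trimethyl-4-(triethylsilyloxy)dodeca-2,6,10-triene | ClC/C(C)=C\[C@H](O[Si](CC)(CC)CC)C/C(C)=C\CC/C(C)=C\COCc1ccc(OC)cc1 | intermediate
24 | (2Z,6Z,9R,10Z)-12-chloro-3,7,11-trimethyl-9-(triethylsilyloxy)dodeca-2,6,10-trien-1-ol | ClC/C(C)=C\[C@H](O[Si](CC)(CC)CC)C/C(C)=C\CC/C(C)=C\CO | intermediate
25 | sodium alkoxide of 24 | ClC/C(C)=C\[C@H](O[Si](CC)(CC)CC)C/C(C)=C\CC/C(C)=C\C[O-].[Na+] | intermediate (not isolated)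
26 | (3Z,5R,7Z,11Z)-3,7,11-trimethyl-5-(triethylsilyloxy)-1-oxacyclotrideca-3,7,11-triene | C/C1=C/COC/C(C)=C\[C@H](O[Si](CC)(CC)CC)C/C(C)=C\CC1 | intermediate (key-step precursor)
27 | 26 lithiated at its ring carbon 13 (overview C3; configuration there not defined) | C/C1=C/C([Li])OC/C(C)=C\[C@H](O[Si](CC)(CC)CC)C/C(C)=C\CC1 | intermediate (not isolated)
28 | lithium (1Z,3R,4R,5R,7Z)-1,7-dimethyl-4-(prop-1-en-2-yl)-5-(triethylsilyloxy)cyclodeca-1,7-dien-3-olate | C/C1=C/[C@@H]([O-])[C@@H](C(C)=C)[C@H](O[Si](CC)(CC)CC)C/C(C)=C\CC1.[Li+] | intermediate (not isolated)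
29 | (1Z,3R,4R,5R,7Z)-1,7-dimethyl-4-(prop-1-en-2-yl)-5-(triethylsilyloxy)cyclodeca-1,7-dien-3-ol | C/C1=C/[C@@H](O)[C@@H](C(C)=C)[C@H](O[Si](CC)(CC)CC)C/C(C)=C\CC1 | intermediate (key-step product)
30 | (1Z,3R,4R,5R,7Z)-1,7-dimethyl-4-(propan-2-yl)-5-(triethylsilyloxy)cyclodeca-1,7-dien-3-ol | C/C1=C/[C@@H](O)[C@@H](C(C)C)[C@H](O[Si](CC)(CC)CC)C/C(C)=C\CC1 | intermediate
31 | (1Z,3R,4S,5R,7Z)-3-(tert-butyldimethylsilyloxy)-1,7-dimethyl-4-(propan-2-yl)-5-(triethylsilyloxy)cyclodeca-1,7-diene (descriptor at C4 changes by priority only) | C/C1=C/[C@@H](O[Si](C)(C)C(C)(C)C)[C@@H](C(C)C)[C@H](O[Si](CC)(CC)CC)C/C(C)=C\CC1 | intermediate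
32 | (1Z,3R,4S,5R,7Z)-3-(tert-butyldimethylsilyloxy)-1,7-dimethyl-4-(propan-2-yl)cyclodeca-1,7-dien-5-ol | C/C1=C/[C@@H](O[Si](C)(C)C(C)(C)C)[C@@H](C(C)C)[C@H](O)C/C(C)=C\CC1 | intermediate
33 | 4-hydroxybenzoic acid | OC(=O)c1ccc(O)cc1 | starting material
34 | tert-butyldimethylsilyl 4-(tert-butyldimethylsilyloxy)benzoate | CC(C)(C)[Si](C)(C)OC(=O)c1ccc(O[Si](C)(C)C(C)(C)C)cc1 | intermediate (not isolated)
35 | 4-(tert-butyldimethylsilyloxy)benzoic acid | CC(C)(C)[Si](C)(C)Oc1ccc(C(=O)O)cc1 | intermediate
36 | 4-(tert-butyldimethylsilyloxy)benzoic 2,4,6-trichlorobenzoic anhydride | CC(C)(C)[Si](C)(C)Oc1ccc(cc1)C(=O)OC(=O)c1c(Cl)cc(Cl)cc1Cl | intermediate (not isolated)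
37 | (1Z,3R,4S,5R,7Z)-3-(tert-butyldimethylsilyloxy)-1,7-dimethyl-4-(propan-2-yl)cyclodeca-1,7-dien-5-yl 4-(tert-butyldimethylsilyloxy)benzoate | C/C1=C/[C@@H](O[Si](C)(C)C(C)(C)C)[C@@H](C(C)C)[C@H](OC(=O)c2ccc(O[Si](C)(C)C(C)(C)C)cc2)C/C(C)=C\CC1 | intermediate
38 | (1Z,3R,4R,5R,7Z)-3-hydroxy-1,7-dimethyl-4-(propan-2-yl)cyclodeca-1,7-dien-5-yl 4-hydroxybenzoate | C/C1=C/[C@@H](O)[C@@H](C(C)C)[C@H](OC(=O)c2ccc(O)cc2)C/C(C)=C\CC1 | target

**Step count**

Total: 20 steps. Longest linear sequence: 18 steps (1–4, 6–17, 19, 20); steps 5 and 18 are side branches.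

**Steps most likely to fail**

1. Step 14. Deprotonation may occur at C12 instead of C3, after which the allyl anion can expel triethylsilanolate from C5 or undergo a [1,2]-shift; if the [2,3]-shift does occur, face selection at C4 may be incomplete. The fallback closes the same C3–C4 bond by a chromium-mediated allylation, sets out from 24 and returns at 29. Oxidation of 24 with MnO2 in CH2Cl2 would give the Z-enal (2Z,6Z,9R,10Z)-12-chloro-3,7,11-trimethyl-9-(triethylsilyloxy)dodeca-2,6,10-trienal F1. Treatment of F1 with CrCl2 (divalent chromium) and NaI in THF/DMF at high dilution would generate an allylchromium species (trivalent chromium) at C12 that adds through C4 to the aldehyde carbon C3 (intramolecular Nozaki–Hiyama allylation, known for ten-membered terpenoid rings). This gives the ten-membered isopropenyl carbinol directly. The chair transition state of such allylations normally gives the anti relationship, so the C3 epimer (1Z,3S,4R,5R,7Z)-1,7-dimethyl-4-(prop-1-en-2-yl)-5-(triethylsilyloxy)cyclodeca-1,7-dien-3-ol F2 is expected. Mitsunobu inversion of F2 (4-nitrobenzoic acid, PPh3, diisopropyl azodicarboxylate) would give the 4-nitrobenzoate of 29 F3, and K2CO3 in MeOH would then release 29.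

2. Step 13. Intermolecular etherification to oligomers, or SN2′ attack and 1,4-elimination at the branched 2-methylallyl chloride, may outrun the 13-membered closure. The fallback closes the other C–O bond (O–C3) with the unbranched neryl-type chloride as electrophile, sets out from 20 and returns at 26. Buffered DDQ on 20 would give ethyl (2Z,4R,6Z,10Z)-12-hydroxy-2,6,10-trimethyl-4-(triethylsilyloxy)dodeca-2,6,10-trienoate F4. MsCl/Et3N followed by LiCl would give ethyl (2Z,4R,6Z,10Z)-12-chloro-2,6,10-trimethyl-4-(triethylsilyloxy)dodeca-2,6,10-trienoate F5. Reduction with i-Bu2AlH at −78 °C would give (2Z,4R,6Z,10Z)-12-chloro-2,6,10-trimethyl-4-(triethylsilyloxy)dodeca-2,6,10-trien-1-ol F6, and NaH at high dilution would close it to 26.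

3. Step 4. Z/E control may erode and iodination of the ylide may be incomplete, so that the E-iodide or the non-iodinated alkene accompanies 11. The fallback builds the same alkenyl halide geometry by cross-coupling, sets out from 6 and returns at 15 through the same alkenyllithium 14. CBr4/PPh3 (first stage of the Corey–Fuchs sequence) would convert 6 into 1-({[(2Z)-7,7-dibromo-3-methylhepta-2,6-dien-1-yl]oxy}methyl)-4-methoxybenzene F7. A trans-selective Negishi mono-methylation (MeZnCl, Pd(P(t-Bu)3)2, zerovalent palladium, THF) would replace the bromine trans to the chain and give 1-({[(2Z,6Z)-7-bromo-3-methylocta-2,6-dien-1-yl]oxy}methyl)-4-methoxybenzene F8. Bromine–lithium exchange of F8 with t-BuLi gives 14, which is used as in step 6.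

**Further compounds**

F1 | step 14 | (2Z,6Z,9R,10Z)-12-chloro-3,7,11-trimethyl-9-(triethylsilyloxy)dodeca-2,6,10-trienal | ClC/C(C)=C\[C@H](O[Si](CC)(CC)CC)C/C(C)=C\CC/C(C)=C\C=O
F2 | step 14 | (1Z,3S,4R,5R,7Z)-1,7-dimethyl-4-(prop-1-en-2-yl)-5-(triethylsilyloxy)cyclodeca-1,7-dien-3-ol | C/C1=C/[C@H](O)[C@@H](C(C)=C)[C@H](O[Si](CC)(CC)CC)C/C(C)=C\CC1
F3 | step 14 | (1Z,3R,4R,5R,7Z)-1,7-dimethyl-4-(prop-1-en-2-yl)-5-(triethylsilyloxy)cyclodeca-1,7-dien-3-yl 4-nitrobenzoate | C/C1=C/[C@@H](OC(=O)c2ccc(cc2)[N+](=O)[O-])[C@@H](C(C)=C)[C@H](O[Si](CC)(CC)CC)C/C(C)=C\CC1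
F4 | step 13 | ethyl (2Z,4R,6Z,10Z)-12-hydroxy-2,6,10-trimethyl-4-(triethylsilyloxy)dodeca-2,6,10-trienoate | CCOC(=O)/C(C)=C\[C@H](O[Si](CC)(CC)CC)C/C(C)=C\CC/C(C)=C\CO
F5 | step 13 | ethyl (2Z,4R,6Z,10Z)-12-chloro-2,6,10-trimethyl-4-(triethylsilyloxy)dodeca-2,6,10-trienoate | CCOC(=O)/C(C)=C\[C@H](O[Si](CC)(CC)CC)C/C(C)=C\CC/C(C)=C\CCl
F6 | step 13 | (2Z,4R,6Z,10Z)-12-chloro-2,6,10-trimethyl-4-(triethylsilyloxy)dodeca-2,6,10-trien-1-ol | OC/C(C)=C\[C@H](O[Si](CC)(CC)CC)C/C(C)=C\CC/C(C)=C\CCl
F7 | step 4 | 1-({[(2Z)-7,7-dibromo-3-methylhepta-2,6-dien-1-yl]oxy}methyl)-4-methoxybenzene | BrC(Br)=CCC/C(C)=C\COCc1ccc(OC)cc1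
F8 | step 4 | 1-({[(2Z,6Z)-7-bromo-3-methylocta-2,6-dien-1-yl]oxy}methyl)-4-methoxybenzene | C/C(Br)=C/CC/C(C)=C\COCc1ccc(OC)cc1
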